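Numbering: ring A = C1–C4, C4a, C11b; ring B = pyran with O5, C6; ring C = dihydrofuran O11–C11a–C6a–C6b–C10a; ring D = methoxy arene; ring E = dimethyldihydropyran on C1 (through O) and C2 (through CH2).
Cuts: O3 is masked as a TIPS ether and a hydroxyl is added back at C8. Ring C is then cut at C6a–C6b and C11a–O11, which gives an A/B/E 2H-chromene and 2-methoxy-1,4-benzoquinone.
Enabling feature: C6a–C11a of ring C is the chromene alkene and C6b–C10a–O11 is a C–C–O edge of the quinone. C11a is benzylic to ring A, whose oxygens at C1 and C4a (ortho) and C3 (para) can carry a positive charge at C11a.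
Further cuts: ring B at C11a–C11b (propargyl Claisen of the O5 propargyl ether). Ring E is cut at its C2–acyl and O–CMe2 bonds, back to phloroglucinol and 3-methylbut-2-enoic acid.
Forward order: ring E is made first as a chromanone. Its C=O chelates the future O3 phenol, so only O5 is propargylated, and it is then reduced to CH2. Ring B follows, then ring C with ring D attached in one step, then removal of the C8 oxygen and desilylation.
Stereochemistry: C6a comes from a chiral titanium TADDOLate in the annulation. C11a follows because the B/C fusion can only close cis, and no later step touches either centre.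

Key step: step 6

Assumption: no model predicts safely which face the titanium TADDOLate selects on this chromene. The route is written with (R,R)-TADDOL, a trial run with assignment of the product decides, and the equally available (S,S)-TADDOL is used if the (6aR,11aR) series results.
Remark on locants: bicyclic compounds carry chroman numbering (O1, C2 gem-dimethyl, C4 benzylic). Chroman O5 becomes pterocarpan O3, chroman O7 becomes O5, chroman C8 becomes C11b and chroman C6 becomes C4.

Step 1
Reactants: 1 phloroglucinol; 2 3-methylbut-2-enoic acid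
Product: 4 5,7-dihydroxy-2,2-dimethylchroman-4-one, via trihydroxyphenyl enone 3 (not isolated)
Conditions: P2O5, MeSO3H, 70 °C
Reagents that add atoms: none
Why: Friedel–Crafts acylation of the threefold symmetric, very nucleophilic arene gives enone 3, whose ortho hydroxyl closes ring E by 6-endo-trig oxa-Michael addition at the gem-dimethyl terminus, and the new acyl group deactivates the ring against a second acylation.

Step 2
Reactants: 4 5,7-dihydroxy-2,2-dimethylchroman-4-one; 5 propargyl bromide
Product: 6 5-hydroxy-2,2-dimethyl-7-(prop-2-yn-1-yloxy)chroman-4-one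
Conditions: K2CO3 (1.1 equiv), 5 (1.05 equiv), acetone, reflux
Reagents that add atoms: none
Why: Williamson ether synthesis in which the 5-OH is locked in a six-membered hydrogen bond to C4=O, so only the free 7-OH, a vinylogous acid para to the acyl carbon, is deprotonated and alkylated.

Step 3
Reactants: 6 5-hydroxy-2,2-dimethyl-7-(prop-2-yn-1-yloxy)chroman-4-one
Product: 9 2,2-dimethyl-7-(prop-2-yn-1-yloxy)chroman-5-ol, via ethyl carbonate 7 (not isolated), via ring-E o-quinone methide 8 (not isolated)
Conditions: ClCO2Et, Et3N, THF, 0 °C; filter; then NaBH4, THF–H2O, 0 °C → rt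
Reagents that add atoms: ethyl chloroformate, CCOC(=O)Cl (its atoms are carried by intermediate 7 only and are lost again before 9)
Why: This is the chloroformate/borohydride deoxygenation of an o-hydroxyaryl ketone, in which hydride reduces the ketone of 7, the carbonate shifts to the new benzylic alkoxide and leaves to give o-quinone methide 8, and a second hydride adds at C4, while alkyne and aryl ether are inert to NaBH4.

Step 4
Reactants: 9 2,2-dimethyl-7-(prop-2-yn-1-yloxy)chroman-5-ol
Product: 10 2,2-dimethyl-7-(prop-2-yn-1-yloxy)-5-(triisopropylsilyloxy)chroman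
Conditions: TIPSCl, imidazole, DMF, rt
Reagents that add atoms: triisopropylsilyl chloride, CC(C)[Si](Cl)(C(C)C)C(C)C
Why: Imidazole-mediated silylation of the only hydroxyl, with TIPS chosen because it tolerates strong heating and Ti(IV) and because its bulk, pushed away from the C4 methylene, lies over C6.

Step 5
Reactants: 10 2,2-dimethyl-7-(prop-2-yn-1-yloxy)-5-(triisopropylsilyloxy)chroman
Product: 13 2,2-dimethyl-5-(triisopropylsilyloxy)-3,4-dihydro-2H,8H-pyrano[2,3-f]chromene, via 8-allenylphenol 11 (not isolated), via vinyl o-quinone methide 12 (not isolated)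
Conditions: PhNEt2, 210 °C, Ar
Reagents that add atoms: none
Why: Aromatic propargyl Claisen rearrangement to C8 and tautomerisation give 11, a 1,5-hydrogen shift gives 12 and an oxa-6π electrocyclisation closes ring B; C8 should win over C6 because the alkyl group on O1 is tied back in ring E whereas the TIPS group covers C6, in line with the general C8 preference of 5,7-dioxygenated chromans.

Step 6
Reactants: 13 2,2-dimethyl-5-(triisopropylsilyloxy)-3,4-dihydro-2H,8H-pyrano[2,3-f]chromene; 14 2-methoxy-1,4-benzoquinone
Product: 16 (6aS,11aS)-8-hydroxy-9-methoxy-3-(triisopropylsilyloxy)pterocarpan carrying ring E at C1/C2, via C11a-cation zwitterion 15 (not isolated)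
Conditions: TiCl4/Ti(OiPr)4 (1:1), (R,R)-TADDOL, toluene, rt, evaporate; 14, CH2Cl2, −78 °C; then 13, −78 → −30 °C; aq. NaHCO3 (promoter 1.5 equiv)
Reagents that add atoms: none
Why: Titanium holds 14 through the C1 carbonyl and the adjacent methoxy oxygen, which activates the C1=O/C6=C5 enone while C4=O remains a deactivated vinylogous ester, so the chromene alkene adds through its β-carbon (future C6a) to quinone C5 (future C6b) in a Michael-type step and gives zwitterion 15, whose C11a cation is delocalised onto the ring A oxygens at C1, C4a and C3. The former C4 oxygen, now flanking the new bond, captures C11a in a 5-exo-trig closure of ring C (the cation read as its ring A quinone-methide oxonium form, with C11a=C11b exocyclic to the new ring), and loss of the C6b proton rearomatises ring D to the titanium phenoxide of 16, which is freed on work-up. The closest known reaction type is this one itself, the Ti(IV)-promoted formal [3+2] annulation of 2-alkoxy-1,4-benzoquinones with styrenes and 2H-chromenes, for which TADDOLate-modified promoters are established. C6a is set in the C–C bond-forming event by the ligand, whose phenyl groups shield one face of the chelated quinone and leave one orientation for the prochiral alkene, whereas C11a is set by the substrate, because a five-membered ring can be closed across the C6a–C11a bond of six-membered ring B only in the cis sense. The step needs site selectivity on the quinone (secured by the chelating 2-methoxy group), the right alkene polarity (secured by the three donor oxygens ortho, ortho and para to C11b), the [3+2] rather than the [2+2] mode (favoured by the long-lived cation and by warming, since the [2+2] mode is reversible under Ti(IV)) and attack by the alkene rather than by the free ring A position C4 (flanked by the TIPS ether).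

Step 7
Reactants: 16 (6aS,11aS)-8-hydroxy-9-methoxy-3-(triisopropylsilyloxy)pterocarpan carrying ring E at C1/C2
Product: 17 the corresponding (6aS,11aS)-8-trifluoromethanesulfonate
Conditions: PhNTf2, Et3N, DMAP (cat.), CH2Cl2, rt
Reagents that add atoms: N-phenylbis(trifluoromethanesulfonimide), FC(F)(F)S(=O)(=O)N(c1ccccc1)S(=O)(=O)C(F)(F)F
Why: Sulfonylation of the only free hydroxyl with a mild triflyl donor under amine base, free of strong acid, so the ionisable C11a–O11 bond and the silyl ether are left alone.

Step 8
Reactants: 17 (6aS,11aS)-8-trifluoromethanesulfonate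
Product: 18 (6aS,11aS)-9-methoxy-3-(triisopropylsilyloxy)pterocarpan carrying ring E at C1/C2 (O-TIPS target)
Conditions: Pd(OAc)2 (5 mol %), dppf, HCO2H, Et3N, DMF, 70 °C
Reagents that add atoms: none
Why: Palladium-catalysed transfer hydrogenolysis of an aryl triflate (oxidative addition at C8–O, exchange for formate, decarboxylation, reductive elimination), in which dppf helps the electron-rich triflate and a homogeneous Pd(0) catalyst leaves the benzylic C11a–O11 bond intact; any silyl loss here would only anticipate step 9.

Step 9
Reactants: 18 O-TIPS target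
Product: 19 target, (6aS,11aS)-3-hydroxy-9-methoxypterocarpan carrying ring E at C1/C2
Conditions: TBAF, AcOH, THF, 0 °C
Reagents that add atoms: none
Why: Fluoride-induced cleavage of the aryl silyl ether driven by Si–F bond formation and buffered so that the phenoxide is protonated at once; neither stereocentre carries an acidic hydrogen, so the (6aS,11aS) configuration is kept.

Compound list
1 | phloroglucinol | Oc1cc(O)cc(O)c1 | starting material
2 | 3-methylbut-2-enoic acid | CC(C)=CC(=O)O | starting material
3 | 3-methyl-1-(2,4,6-trihydroxyphenyl)but-2-en-1-one | CC(C)=CC(=O)c1c(O)cc(O)cc1O | intermediate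
4 | 5,7-dihydroxy-2,2-dimethylchroman-4-one | CC1(C)CC(=O)c2c(O1)cc(O)cc2O | intermediate
5 | propargyl bromide | C#CCBr | starting material
6 | 5-hydroxy-2,2-dimethyl-7-(prop-2-yn-1-yloxy)chroman-4-one | CC1(C)CC(=O)c2c(O1)cc(OCC#C)cc2O | intermediate
7 | ethyl 2,2-dimethyl-4-oxo-7-(prop-2-yn-1-yloxy)chroman-5-yl carbonate | CCOC(=O)Oc1cc(OCC#C)cc2OC(C)(C)CC(=O)c12 | intermediate
8 | 2,2-dimethyl-7-(prop-2-yn-1-yloxy)-2H-chromen-5(3H)-one (o-quinone methide, C4=C4a, C5=O) | CC1(C)CC=C2C(=O)C=C(OCC#C)C=C2O1 | intermediate
9 | 2,2-dimethyl-7-(prop-2-yn-1-yloxy)chroman-5-ol | CC1(C)CCc2c(O1)cc(OCC#C)cc2O | intermediate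
10 | 2,2-dimethyl-7-(prop-2-yn-1-yloxy)-5-(triisopropylsilyloxy)chroman | CC1(C)CCc2c(O1)cc(OCC#C)cc2O[Si](C(C)C)(C(C)C)C(C)C | intermediate
11 | 2,2-dimethyl-8-(propa-1,2-dien-1-yl)-5-(triisopropylsilyloxy)chroman-7-ol | CC1(C)CCc2c(O1)c(C=C=C)c(O)cc2O[Si](C(C)C)(C(C)C)C(C)C | intermediate
12 | (8Z)-2,2-dimethyl-8-(prop-2-en-1-ylidene)-5-(triisopropylsilyloxy)-3,4-dihydro-2H-chromen-7(8H)-one | C=C/C=C1\C(=O)C=C(O[Si](C(C)C)(C(C)C)C(C)C)C2=C1OC(C)(C)CC2 | intermediate
13 | 2,2-dimethyl-5-(triisopropylsilyloxy)-3,4-dihydro-2H,8H-pyrano[2,3-f]chromene (A/B/E chromene, C9=C10 is the future C6a–C11a) | C1=Cc2c(cc(O[Si](C(C)C)(C(C)C)C(C)C)c3c2OC(C)(C)CC3)OC1 | intermediate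
14 | 2-methoxy-1,4-benzoquinone | COC1=CC(=O)C=CC1=O | starting material
15 | C11a benzylic cation / C8 oxide zwitterion (titanium omitted; the former quinone C5 centre is undefined and is lost on aromatisation) | COC1=CC(=O)C(C=C1[O-])[C@H]1COc2cc(O[Si](C(C)C)(C(C)C)C(C)C)c3CCC(C)(C)Oc3c2[CH+]1 | intermediate
16 | (6aS,11aS)-8-hydroxy-9-methoxy-3-(triisopropylsilyloxy)pterocarpan with a 2,2-dimethyl-3,4-dihydro-2H-pyran ring fused at C1 (O) and C2 (CH2) | COc1c(O)cc2c(c1)O[C@@H]1c3c(cc(O[Si](C(C)C)(C(C)C)C(C)C)c4c3OC(C)(C)CC4)OC[C@H]21 | intermediate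
17 | 8-trifluoromethanesulfonate of 16, (6aS,11aS) | COc1c(OS(=O)(=O)C(F)(F)F)cc2c(c1)O[C@@H]1c3c(cc(O[Si](C(C)C)(C(C)C)C(C)C)c4c3OC(C)(C)CC4)OC[C@H]21 | intermediate
18 | O3-TIPS ether of the target, (6aS,11aS) | COc1ccc2c(c1)O[C@@H]1c3c(cc(O[Si](C(C)C)(C(C)C)C(C)C)c4c3OC(C)(C)CC4)OC[C@H]21 | intermediate
19 | (6aS,11aS)-3-hydroxy-9-methoxypterocarpan with a 2,2-dimethyl-3,4-dihydro-2H-pyran ring fused at C1 (O) and C2 (CH2) | COc1ccc2c(c1)O[C@@H]1c3c(cc(O)c4c3OC(C)(C)CC4)OC[C@H]21 | target

Total step count: 9. Longest linear sequence: 9 steps (1 → 19); 14 is used as purchased.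

Steps most likely to fail

Step 6. Facial selectivity may be poor, because this unusually nucleophilic alkene may react through ligand-free chlorotitanium species faster than through the TADDOLate. Part of the material may also be diverted into the [2+2] mode. The fallback moves the source of chirality from the promoter to a resolution. Setting out from 13 and 14, the annulation is run with achiral TiCl4/Ti(OiPr)4 in CH2Cl2, which should give 16 as a racemate with its mirror image, the (6aR,11aR)-phenol F1. The C8 phenol created by the annulation is acylated with (1S)-camphanic chloride (Et3N, DMAP, CH2Cl2) to the (6aS,11aS)-camphanate F2 and the (6aR,11aR)-camphanate F3. These are separated by crystallisation or chromatography. LiOH in THF–water at 0 °C cleaves F2, and the route is rejoined at 16.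

Step 5. The propargyl unit may migrate to C6 instead of C8, or the electron-rich product may degrade at the high temperature. The fallback fixes the site of C–C bond formation with a halogen before ring B is closed, and closes the ring by metathesis instead of a pericyclic cascade. Setting out from 10, semihydrogenation over Lindlar catalyst (H2, quinoline, EtOAc) should give the 7-allyl ether F4. NBS in CH2Cl2 at −78 → 0 °C brominates the more accessible and more nucleophilic C8 to the 8-bromo allyl ether F5, whose substitution pattern can be checked and purified at this stage. Stille coupling with tributyl(vinyl)stannane (Pd(PPh3)4, toluene, 110 °C) gives the 8-vinyl allyl ether F6. Ring-closing metathesis (second-generation Grubbs catalyst, CH2Cl2, 40 °C) rejoins the route at 13.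

Step 3. Deoxygenation may be incomplete, because aqueous borohydride can cleave the carbonate before it migrates, and the reduction then stalls at the benzylic alcohol level. The fallback avoids the carbonyl group altogether. Setting out from 1 (used in excess), acid-catalysed annulation with 2-methylbut-3-en-2-ol (Amberlyst 15, THF–heptane, 65 °C; Friedel–Crafts prenylation followed by ring closure) should give 2,2-dimethylchroman-5,7-diol F7. One equivalent of 5 with K2CO3 in acetone then alkylates the less hindered 7-OH preferentially, isomeric and double ethers are removed by chromatography, and the route is rejoined at 9.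

Further compounds
F1 | step 6 | (6aR,11aR)-enantiomer of 16 | COc1c(O)cc2c(c1)O[C@H]1c3c(cc(O[Si](C(C)C)(C(C)C)C(C)C)c4c3OC(C)(C)CC4)OC[C@@H]21
F2 | step 6 | (1S,4R)-camphanate of 16 at O8, (6aS,11aS) | CC1(C)[C@@]2(C)CC[C@@]1(OC2=O)C(=O)Oc1cc2c(cc1OC)O[C@@H]1c3c(cc(O[Si](C(C)C)(C(C)C)C(C)C)c4c3OC(C)(C)CC4)OC[C@H]21
F3 | step 6 | (1S,4R)-camphanate of F1 at O8, (6aR,11aR) | CC1(C)[C@@]2(C)CC[C@@]1(OC2=O)C(=O)Oc1cc2c(cc1OC)O[C@H]1c3c(cc(O[Si](C(C)C)(C(C)C)C(C)C)c4c3OC(C)(C)CC4)OC[C@@H]21
F4 | step 5 | 7-(allyloxy)-2,2-dimethyl-5-(triisopropylsilyloxy)chroman | CC1(C)CCc2c(O1)cc(OCC=C)cc2O[Si](C(C)C)(C(C)C)C(C)C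
F5 | step 5 | 7-(allyloxy)-8-bromo-2,2-dimethyl-5-(triisopropylsilyloxy)chroman | CC1(C)CCc2c(O1)c(Br)c(OCC=C)cc2O[Si](C(C)C)(C(C)C)C(C)C
F6 | step 5 | 7-(allyloxy)-2,2-dimethyl-5-(triisopropylsilyloxy)-8-vinylchroman | CC1(C)CCc2c(O1)c(C=C)c(OCC=C)cc2O[Si](C(C)C)(C(C)C)C(C)C
F7 | step 3 | 2,2-dimethylchroman-5,7-diol | CC1(C)CCc2c(O1)cc(O)cc2O
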